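**Retrosynthetic overview**
1. Last C–O bonds: the two angelate esters, put on a 6β,10α-diol of the cis-fused dauc-8-ene core whose C2 hydroxyl is masked as a silyl ether.
2. The C6 and C10 carbinols come from a 6,10-dione: C6 by reduction directed by the C4 hydroxyl, C10 by enone formation and 1,2-reduction.
3. Seven-membered ring: glycol cleavage of a cyclobutane-1,2-diol made by [2+2] photocycloaddition of a 4-silyloxy-3-methylcyclopentenone with an enediol bis-silyl ether (sets C1 and C5); isopropyl is added to the C4 ketone before the cleavage.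
4. Key disconnection: the C2–O bond, made by an enantioselective γ-C–H hydroxylation of achiral 3-methylcyclopent-2-enone (new); it is the only step that brings in chirality, and every other stereocentre is relayed from it.
5. Ring order: the five-membered ring is present from the start; the seven-membered ring is formed second ([2+2], then C6–C10 cleavage).

Assumption: locants follow daucane numbering (C1 methyl-bearing ring-fusion carbon, C2 CHOH, C4 C(OH)iPr, C5 ring-fusion CH, C6 and C10 acyloxy carbons, C8=C9), β means the same ring face as the C1 methyl, the target is read as (1R,2R,4S,5R,6R,10R) with a cis ring fusion, and TBS = tert-butyldimethylsilyl, TMS = trimethylsilyl.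

**Route**

Step 1
Reactants: 1 3-methylcyclopent-2-en-1-one
Product: 2 (R)-4-hydroxy-3-methylcyclopent-2-en-1-one
Conditions: unspecific peroxygenase (fungal heme-thiolate enzyme, variant selected by screening for the (R)-alcohol), H2O2 (1.2 equiv, syringe pump), potassium phosphate buffer pH 7.0, acetone (5 vol%), 25 °C, stopped at about 85% conversion
Reagents that add atoms: hydrogen peroxide, OO
Why: Proposed new method: hydrogen peroxide turns the resting heme-thiolate iron into its oxo-iron porphyrin radical cation, which abstracts the weakest hydrogen of 1 (the ring CH2 that is allylic and γ to the carbonyl, while the electron-poor alkene resists epoxidation) and rebounds OH inside the chiral pocket so that only the pro-R hydrogen is replaced, giving the (R)-carbinol that becomes C2 of the target; the closest known reaction type is the peroxygenase or cytochrome P450 γ-hydroxylation of isophorone to 4-hydroxyisophorone, which has not been shown for a β-methylcyclopentenone.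

Step 2
Reactants: 2 (R)-4-hydroxy-3-methylcyclopent-2-en-1-one
Product: 3 (R)-4-(tert-butyldimethylsilyloxy)-3-methylcyclopent-2-en-1-one
Conditions: TBSCl, imidazole, DMF, 0 → 23 °C
Reagents that add atoms: tert-butyldimethylsilyl chloride, CC(C)(C)[Si](C)(C)Cl
Why: Imidazole-promoted O-silylation (Corey protocol) protects the secondary allylic alcohol under conditions too mild for β-elimination of the 4-oxygenated cyclopentenone, and no stereocentre is touched.

Step 3
Reactants: 4 dimethyl 3-methylpentanedioate
Product: 5 4-methyl-1,2-bis(trimethylsilyloxy)cyclopent-1-ene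
Conditions: Na (4.2 equiv), Me3SiCl (4.5 equiv), toluene, reflux
Reagents that add atoms: chlorotrimethylsilane (two molecules are incorporated), C[Si](C)(C)Cl
Why: Acyloin condensation in the Rühlmann modification couples the two ester carbonyls and traps the enediolate as its bis-silyl ether, the electron-rich alkene partner for step 4 (its methyl-bearing carbon is not stereogenic in this symmetric ring).

Step 4
Reactants: 3 (R)-4-(tert-butyldimethylsilyloxy)-3-methylcyclopent-2-en-1-one; 5 4-methyl-1,2-bis(trimethylsilyloxy)cyclopent-1-ene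
Product: 6 cis-anti-cis photoadduct 5-(tert-butyldimethylsilyloxy)-6,9-dimethyl-1,7-bis(trimethylsilyloxy)tricyclo[5.3.0.0(2,6)]decan-3-one (daucane locants: 1β-methyl; 5β-H; 2β-OTBS; 4-oxo; 6α,10α-bis-OTMS; C6–C10 bond; C8 epimers)
Conditions: hν (medium-pressure Hg lamp, λ > 330 nm), 5 (3 equiv), CH2Cl2, −40 °C
Reagents that add atoms: none
Why: Triplet enone–alkene [2+2] photocycloaddition: the alkene adds to the enone face anti to the neighbouring silyloxy group, so the new C1–C10 bond is trans to C2–O (angular methyl cis to it), and the four-membered ring can only close cis, which places H5 cis to the methyl; the cyclobutane and C8 centres that form as mixtures are erased in steps 6 and 8.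

Step 5
Reactants: 6 cis-anti-cis photoadduct; 7 isopropylmagnesium chloride
Product: 8 5-(tert-butyldimethylsilyloxy)-3-isopropyl-6,9-dimethyl-1,7-bis(trimethylsilyloxy)tricyclo[5.3.0.0(2,6)]decan-3-ol (4α-OH; 4β-isopropyl)
Conditions: LaCl3·2LiCl, THF, 0 °C; aq NH4Cl
Reagents that add atoms: none
Why: Lanthanum-promoted Grignard 1,2-addition suppresses enolisation and loss of the β-silyloxy groups, and the nucleophile enters on the convex face of the bicyclo[3.2.0]heptanone unit, anti to the cyclobutane, which places isopropyl cis to H5 and the new tertiary OH α at C4.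

Step 6
Reactants: 8 tricyclic tertiary carbinol
Product: 10 2β-(tert-butyldimethylsilyloxy)-4α-hydroxy-5βH-daucane-6,10-dione (cis-fused; C8 epimers), via cis-cyclobutane-1,2-diol 9 (not isolated)
Conditions: K2CO3, MeOH, 0 °C; then Pb(OAc)4, CH2Cl2, −20 °C
Reagents that add atoms: none
Why: Mild methanolysis removes only the two trimethylsilyl ethers, and strain-driven Criegee glycol cleavage of the cis-diol with lead tetraacetate opens the C6–C10 bond to the seven-membered 6,10-dione under neutral conditions, so C1, C2, C4 and C5 are untouched and the β-hydroxy ketone neither epimerises nor undergoes retro-aldol cleavage.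

Step 7
Reactants: 10 2β-(tert-butyldimethylsilyloxy)-4α-hydroxy-5βH-daucane-6,10-dione
Product: 11 2β-(tert-butyldimethylsilyloxy)-4α,6β-dihydroxy-5βH-daucan-10-one
Conditions: Me4NBH(OAc)3, MeCN/AcOH (1:1), −30 → 0 °C
Reagents that add atoms: none
Why: Evans–Saksena hydroxyl-directed reduction: the C4 alkoxy(diacetoxy)borohydride delivers hydride to the α face of the C6 carbonyl (the face on which the C4 oxygen sits), giving the 4,6-anti diol with C6–OH β (cis to H5), while the C10 ketone has no β-hydroxyl and is not reduced by this mild reagent.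

Step 8
Reactants: 11 2β-(tert-butyldimethylsilyloxy)-4α,6β-dihydroxy-5βH-daucan-10-one
Product: 13 2β-(tert-butyldimethylsilyloxy)-4α,6β-dihydroxy-5βH-dauc-8-en-10-one, via 9-phenylselanyl ketone 12 (not isolated)
Conditions: PhSeCl, EtOAc, 23 °C; then pyridine, H2O2 (30%), CH2Cl2, 0 → 23 °C
Reagents that add atoms: none
Why: Acid-catalysed α-selenenylation can only take place at C9 because C1 is quaternary, and the selenoxide syn-elimination (Reich–Sharpless dehydrogenation) can only run toward C8, which installs the C8=C9 alkene regiospecifically and merges the two C8 epimers.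

Step 9
Reactants: 13 2β-(tert-butyldimethylsilyloxy)-4α,6β-dihydroxy-5βH-dauc-8-en-10-one
Product: 14 2β-(tert-butyldimethylsilyloxy)-5βH-dauc-8-ene-4α,6β,10α-triol
Conditions: NaBH4, CeCl3·7H2O, MeOH, −78 °C
Reagents that add atoms: none
Why: Luche 1,2-reduction of the enone: hydride approaches C10 anti to the larger α-substituent on C1 (the ring carbon C2; Felkin–Anh control), that is from the face of the angular methyl, so the new C10–OH is α (trans to the methyl) and the other hydroxyls are unaffected.

Step 10
Reactants: 14 2β-(tert-butyldimethylsilyloxy)-5βH-dauc-8-ene-4α,6β,10α-triol; 15 angelic acid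
Product: 17 6β,10α-bis(angeloyloxy)-2β-(tert-butyldimethylsilyloxy)-5βH-dauc-8-en-4α-ol, via angelic 2,4,6-trichlorobenzoic anhydride 16 (not isolated)
Conditions: 15 (3.0 equiv), 2,4,6-Cl3C6H2COCl (3.0 equiv), Et3N (3.3 equiv), toluene, 23 °C, 2 h; then 14 (1.0 equiv), 80 °C
Reagents that add atoms: angelic acid (the second of the two molecules of 15 that are incorporated), C/C=C(/C)C(=O)O
Why: Yamaguchi-type mixed-anhydride esterification without a nucleophilic amine catalyst: two molecules of 16, each made from one molecule of 15, acylate the C6 and C10 secondary alcohols at the unhindered angeloyl carbonyl with retention at both carbinol centres and without Z-to-E isomerisation to tiglate, while the tertiary C4–OH is too hindered to react and C2 is silyl-protected.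

Step 11
Reactants: 17 6β,10α-bis(angeloyloxy)-2β-(tert-butyldimethylsilyloxy)-5βH-dauc-8-en-4α-ol
Product: 18 6β,10α-bis(angeloyloxy)-5βH-dauc-8-ene-2β,4α-diol (target CNP0249167.1)
Conditions: HF·pyridine, pyridine, THF, 0 → 23 °C
Reagents that add atoms: none
Why: Fluoride-mediated Si–O cleavage under buffered, non-basic conditions frees the C2 hydroxyl without acyl migration, angelate isomerisation or ionisation of the allylic ester, and no stereocentre changes.

**Compound list**
1 | 3-methylcyclopent-2-en-1-one | CC1=CC(=O)CC1 | starting material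
2 | (R)-4-hydroxy-3-methylcyclopent-2-en-1-one | CC1=CC(=O)C[C@H]1O | intermediate
3 | (R)-4-(tert-butyldimethylsilyloxy)-3-methylcyclopent-2-en-1-one | CC1=CC(=O)C[C@H]1O[Si](C)(C)C(C)(C)C | intermediate
4 | dimethyl 3-methylpentanedioate (dimethyl 3-methylglutarate) | COC(=O)CC(C)CC(=O)OC | starting material
5 | 4-methyl-1,2-bis(trimethylsilyloxy)cyclopent-1-ene | CC1CC(O[Si](C)(C)C)=C(O[Si](C)(C)C)C1 | intermediate
6 | cis-anti-cis photoadduct 5-(tert-butyldimethylsilyloxy)-6,9-dimethyl-1,7-bis(trimethylsilyloxy)tricyclo[5.3.0.0(2,6)]decan-3-one; daucane locants 1β-methyl, 5β-H, 2β-OTBS, 4-oxo, 6α,10α-bis-OTMS, extra C6–C10 bond, both C8 epimers | C[Si](C)(C)O[C@]13CC(C)C[C@]3(O[Si](C)(C)C)[C@@]2(C)[C@H](O[Si](C)(C)C(C)(C)C)CC(=O)[C@@H]12 | intermediate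
7 | isopropylmagnesium chloride | CC(C)[Mg]Cl | starting material
8 | 5-(tert-butyldimethylsilyloxy)-3-isopropyl-6,9-dimethyl-1,7-bis(trimethylsilyloxy)tricyclo[5.3.0.0(2,6)]decan-3-ol; as 6 with 4α-OH and 4β-isopropyl | C[Si](C)(C)O[C@]13CC(C)C[C@]3(O[Si](C)(C)C)[C@@]2(C)[C@H](O[Si](C)(C)C(C)(C)C)C[C@](O)(C(C)C)[C@@H]12 | intermediate
9 | 5-(tert-butyldimethylsilyloxy)-3-isopropyl-6,9-dimethyltricyclo[5.3.0.0(2,6)]decane-1,3,7-triol; cis-cyclobutane-1,2-diol, not isolated | O[C@]13CC(C)C[C@]3(O)[C@@]2(C)[C@H](O[Si](C)(C)C(C)(C)C)C[C@](O)(C(C)C)[C@@H]12 | intermediate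
10 | 2β-(tert-butyldimethylsilyloxy)-4α-hydroxy-5βH-daucane-6,10-dione; cis-fused, both C8 epimers | O=C1CC(C)CC(=O)[C@@]2(C)[C@H](O[Si](C)(C)C(C)(C)C)C[C@](O)(C(C)C)[C@@H]12 | intermediate
11 | 2β-(tert-butyldimethylsilyloxy)-4α,6β-dihydroxy-5βH-daucan-10-one; both C8 epimers | O[C@@H]1CC(C)CC(=O)[C@@]2(C)[C@H](O[Si](C)(C)C(C)(C)C)C[C@](O)(C(C)C)[C@@H]12 | intermediate
12 | 9-(phenylselanyl) derivative of 11; C8 and C9 epimers, not isolated | O[C@@H]1CC(C)C([Se]c3ccccc3)C(=O)[C@@]2(C)[C@H](O[Si](C)(C)C(C)(C)C)C[C@](O)(C(C)C)[C@@H]12 | intermediate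
13 | 2β-(tert-butyldimethylsilyloxy)-4α,6β-dihydroxy-5βH-dauc-8-en-10-one | O[C@@H]1CC(C)=CC(=O)[C@@]2(C)[C@H](O[Si](C)(C)C(C)(C)C)C[C@](O)(C(C)C)[C@@H]12 | intermediate
14 | 2β-(tert-butyldimethylsilyloxy)-5βH-dauc-8-ene-4α,6β,10α-triol | O[C@@H]1CC(C)=C[C@@H](O)[C@@]2(C)[C@H](O[Si](C)(C)C(C)(C)C)C[C@](O)(C(C)C)[C@@H]12 | intermediate
15 | angelic acid, (Z)-2-methylbut-2-enoic acid | C/C=C(/C)C(=O)O | starting material
16 | angelic 2,4,6-trichlorobenzoic anhydride; not isolated | C/C=C(/C)C(=O)OC(=O)c1c(Cl)cc(Cl)cc1Cl | intermediate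
17 | 6β,10α-bis(angeloyloxy)-2β-(tert-butyldimethylsilyloxy)-5βH-dauc-8-en-4α-ol | C/C=C(/C)C(=O)O[C@@H]1CC(C)=C[C@@H](OC(=O)/C(C)=C\C)[C@@]2(C)[C@H](O[Si](C)(C)C(C)(C)C)C[C@](O)(C(C)C)[C@@H]12 | intermediate
18 | (1R,2R,4S,5R,6R,10R)-6β,10α-bis(angeloyloxy)-5βH-dauc-8-ene-2β,4α-diol, CNP0249167.1 | C/C=C(/C)C(=O)O[C@@H]1CC(C)=C[C@@H](OC(=O)/C(C)=C\C)[C@@]2(C)[C@H](O)C[C@](O)(C(C)C)[C@@H]12 | target

**Step count and risks**

Total: 11 steps. Longest linear sequence: 10 steps (steps 1, 2 and 4 to 11; step 3 is a one-step branch).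

The three steps most likely to fail:

Step 1 (the proposed new hydroxylation). It could fail through competing oxidation of the methyl group, over-oxidation to the enedione, or insufficient enantiomeric purity. Fallback with known chemistry, setting out from 1: Wohl–Ziegler bromination (N-bromosuccinimide, azobisisobutyronitrile, PhCF3, reflux) gives racemic 4-bromo-3-methylcyclopent-2-en-1-one F1. Silver-assisted acetolysis (AgOAc, AcOH, 23 °C) then gives racemic 2-methyl-4-oxocyclopent-2-en-1-yl acetate F2. Lipase-catalysed enantioselective hydrolysis (phosphate buffer pH 7, stopped near 45% conversion) is expected to cleave the (R)-acetate, by analogy with the closely related 2-substituted rethrolone acetates, and leaves the (S)-acetate to be separated. The liberated (R)-alcohol is compound 2, where the route is re-entered.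

Step 7 (directed reduction). A tertiary hydroxyl has to exchange onto boron and compete with hemiketal formation at the C10 ketone; undirected hydride would give the 6α-epimer. Fallback, setting out from 10, with the tether made covalent: chlorodimethylsilane, Et3N and 4-(dimethylamino)pyridine in CH2Cl2 silylate the C4 hydroxyl to give the 4-O-dimethylsilyl ether of 10 F3. SnCl4 in CH2Cl2 at −78 °C then effects intramolecular anti-selective carbonyl hydrosilylation to give the cyclic 4α,6β-O-dimethylsilylene derivative F4. K2CO3 in MeOH removes the silylene and gives 11, where the route is re-entered.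

Step 10 (double angeloylation). Both alcohols are hindered (C10 is neopentylic) and each must take up one angeloyl group, so acylation may stop at a mono-ester or be accompanied by isomerisation to tiglate. Fallback, setting out from 14, in which the alkenes are built after acylation: esterification of both alcohols with the saturated acid 2-[bis(2,2,2-trifluoroethoxy)phosphoryl]propanoic acid (2.5 equiv; dicyclohexylcarbodiimide, 4-(dimethylamino)pyridine, CH2Cl2) gives the 6β,10α-bis(phosphonopropanoate) of 14 F5. Still–Gennari olefination with acetaldehyde (KN(SiMe3)2, 18-crown-6, THF, −78 °C) then forms both Z-alkenes and gives 17 directly, where the route is re-entered.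

Further compounds
F1 | step 1 | racemic 4-bromo-3-methylcyclopent-2-en-1-one | CC1=CC(=O)CC1Br
F2 | step 1 | racemic 2-methyl-4-oxocyclopent-2-en-1-yl acetate | CC(=O)OC1CC(=O)C=C1C
F3 | step 7 | 2β-(tert-butyldimethylsilyloxy)-4α-(dimethylsilyloxy)-5βH-daucane-6,10-dione | O=C1CC(C)CC(=O)[C@@]2(C)[C@H](O[Si](C)(C)C(C)(C)C)C[C@](O[SiH](C)C)(C(C)C)[C@@H]12
F4 | step 7 | 2β-(tert-butyldimethylsilyloxy)-4α,6β-(dimethylsilanediyldioxy)-5βH-daucan-10-one | C[Si]3(C)O[C@@H]1CC(C)CC(=O)[C@@]2(C)[C@H](O[Si](C)(C)C(C)(C)C)C[C@](O3)(C(C)C)[C@@H]12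
F5 | step 10 | 6β,10α-bis{2-[bis(2,2,2-trifluoroethoxy)phosphoryl]propanoyloxy}-2β-(tert-butyldimethylsilyloxy)-5βH-dauc-8-en-4α-ol | CC(P(=O)(OCC(F)(F)F)OCC(F)(F)F)C(=O)O[C@@H]1CC(C)=C[C@@H](OC(=O)C(C)P(=O)(OCC(F)(F)F)OCC(F)(F)F)[C@@]2(C)[C@H](O[Si](C)(C)C(C)(C)C)C[C@](O)(C(C)C)[C@@H]12
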